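The flavanone is cut at O1–C8a and, decisively, at C3: this ring C carbon carries a methoxy oxygen, a hydrogen, the C4 carbonyl and the C2 carbinol carbon, exactly the substitution left when a carbene carbon picks up methanol and then an aldehyde. One operation therefore joins a ring A diazomethyl ketone (ortho fluorine as latent leaving group), methanol and the benzyl-protected ring B aldehyde, making the C3–OMe and C2–C3 bonds and both stereocentres as the anti (2R,3R) aldol. Fluoride displacement by the C2 oxygen then closes ring C without touching either centre, and hydrogenolysis frees the two ring B phenols.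

Key step: step 5

Assumption: the sense of induction of the chiral phosphoric acid cannot be predicted with confidence for this aldehyde; the enantiomer used is taken to be the one that favours the (2R,3R) series.
Remark: by CIP analysis the target is the trans (2R,3R) flavanonol 3-methyl ether, and the open-chain adduct with the same descriptors is the anti aldol; ring closure makes or breaks no bond at either centre and leaves the ranking of their substituents unchanged.
Remark: benzyl ethers are kept on ring B because an acyl or silyl group on the oxygen ortho to the carbinol would migrate to the alkoxide in step 6, and because their reductive removal suits the hydroquinone ring.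

Step 1
Reactants: 1 5-fluoro-1,2,3-trimethoxybenzene
Product: 3 1-(6-fluoro-2,3,4-trimethoxyphenyl)ethan-1-one, via aryllithium 2 (not isolated)
Conditions: n-BuLi, THF, −78 °C; MeC(O)N(OMe)Me, −78 to 0 °C; then 1 M HCl
Reagents that add atoms: N-methoxy-N-methylacetamide CC(=O)N(C)OC; n-butyllithium [Li]CCCC (its lithium stays only in 2)
Why: Directed ortho-lithiation is unambiguous because the only two ring hydrogens are equivalent and each lies between fluorine and methoxy, and Weinreb amide acylation stops at the ketone through the chelated tetrahedral adduct (kept cold so that the ortho-fluoro aryllithium does not lose LiF).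

Step 2
Reactants: 3 1-(6-fluoro-2,3,4-trimethoxyphenyl)ethan-1-one
Product: 5 2-diazo-1-(6-fluoro-2,3,4-trimethoxyphenyl)ethan-1-one, via trifluoroacetyl ketone 4 (not isolated)
Conditions: LiN(SiMe3)2, THF, −78 °C; CF3CO2CH2CF3; 1 M HCl work-up; then 4-AcNHC6H4SO2N3, Et3N, H2O, MeCN, rt
Reagents that add atoms: 4-acetamidobenzenesulfonyl azide CC(=O)Nc1ccc(cc1)S(=O)(=O)N=[N+]=[N-]; 2,2,2-trifluoroethyl trifluoroacetate O=C(OCC(F)(F)F)C(F)(F)F (its trifluoroacetyl group stays only in 4)
Why: Danheiser detrifluoroacetylative diazo transfer (a Regitz-type transfer): Claisen trifluoroacetylation activates the methyl group, the sulfonyl azide delivers N2, and retro-Claisen loss of the trifluoroacetyl group as the N-sulfonyl amide leaves the diazomethyl ketone without any diazomethane.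

Step 3
Reactants: 6 2-methoxyhydroquinone
Product: 7 1,4-bis(benzyloxy)-2-methoxybenzene
Conditions: BnBr, K2CO3, DMF, 60 °C, under N2
Reagents that add atoms: benzyl bromide BrCc1ccccc1
Why: Williamson ether synthesis on both phenoxides, run under nitrogen because the hydroquinone anion is air-sensitive.

Step 4
Reactants: 7 1,4-bis(benzyloxy)-2-methoxybenzene
Product: 9 2,5-bis(benzyloxy)-4-methoxybenzaldehyde, via aryl iminium salt 8 (not isolated)
Conditions: POCl3, DMF, 0 to 70 °C; then aq. NaOAc
Reagents that add atoms: N,N-dimethylformamide CN(C)C=O; water O; phosphoryl chloride O=P(Cl)(Cl)Cl (its atoms stay only in the counter-ion of 8)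
Why: Vilsmeier–Haack formylation should go para to the methoxy group and ortho to a benzyloxy group, the only doubly activated position not flanked by two substituents (as in the formylation of 1,2,4-trimethoxybenzene), and hydrolysis of the iminium salt gives the aldehyde.

Step 5
Reactants: 5 2-diazo-1-(6-fluoro-2,3,4-trimethoxyphenyl)ethan-1-one; 9 2,5-bis(benzyloxy)-4-methoxybenzaldehyde; 10 methanol
Product: 11 (2R,3R)-3-[2,5-bis(benzyloxy)-4-methoxyphenyl]-1-(6-fluoro-2,3,4-trimethoxyphenyl)-3-hydroxy-2-methoxypropan-1-one
Conditions: Rh2(OAc)4 (2 mol %), TRIP [3,3'-bis(2,4,6-iPr3C6H2)-1,1'-binaphthyl-2,2'-diyl hydrogen phosphate] (10 mol %, of the handedness that gives the (2R,3R) aldol), 3 Å MS, CH2Cl2, −20 °C; 5 and MeOH (1.5 equiv) added by syringe pump to 9 (2 equiv)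
Reagents that add atoms: none
Why: Rh2(OAc)4, a divalent rhodium carboxylate dimer, expels N2 from 5 to give an electrophilic carbenoid whose carbon is attacked by the oxygen of methanol, forming a protic oxonium ylide (in equilibrium with its enol); before a 1,2-proton shift can collapse it to the simple O–H insertion product, the phosphoric acid, hydrogen-bonded through its OH to the aldehyde oxygen of 9 and through its P=O to the ylide/enol proton, brings the two together in an aldol-type C–C bond formation. The closest known reaction type is the three-component aldol-type trapping of alcohol-derived oxonium ylides of diazo carbonyl compounds by aryl aldehydes under Rh2(OAc)4 and chiral Brønsted acid co-catalysis, here extended to a donor-substituted aldehyde. No ring is closed in this step. Both new stereocentres, the methoxy-bearing carbon and the carbinol carbon (later C3 and C2 of the flavanone), are fixed in that single transition state inside the chiral phosphate pocket, whose 3,3'-aryl groups choose the aldehyde face and the anti arrangement. The step needs chemoselectivity for aldehyde trapping over proton shift together with anti and enantiofacial selectivity; these are served by the unhindered, strongly nucleophilic CH terminus of the ylide from a terminal diazoketone, by keeping 9 in excess while 5 and methanol are fed slowly at low temperature, and by the ortho fluorine of ring A, which does not engage the carbenoid and is carried through unchanged.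

Step 6
Reactants: 11 (2R,3R)-3-[2,5-bis(benzyloxy)-4-methoxyphenyl]-1-(6-fluoro-2,3,4-trimethoxyphenyl)-3-hydroxy-2-methoxypropan-1-one
Product: 12 (2R,3R)-2-[2,5-bis(benzyloxy)-4-methoxyphenyl]-3,5,6,7-tetramethoxy-2,3-dihydro-4H-chromen-4-one
Conditions: Cs2CO3 (1.5 equiv), DMF, 0 °C to rt
Reagents that add atoms: none
Why: Intramolecular SNAr (addition–elimination through a Meisenheimer adduct stabilised by the ortho ketone) forms O1–C8a in a six-membered closure without breaking any bond at C2, which is therefore retained, while the trans-diequatorial (2R,3R) arrangement is also the thermodynamically preferred one at the enolisable C3.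

Step 7
Reactants: 12 (2R,3R)-2-[2,5-bis(benzyloxy)-4-methoxyphenyl]-3,5,6,7-tetramethoxy-2,3-dihydro-4H-chromen-4-one
Product: 13 (2R,3R)-2-(2,5-dihydroxy-4-methoxyphenyl)-3,5,6,7-tetramethoxy-2,3-dihydro-4H-chromen-4-one
Conditions: H2 (1 atm), Pd/C (10 wt % Pd), EtOAc–MeOH, rt; work-up under N2
Reagents that add atoms: none
Why: Hydrogenolysis of the two aryl benzyl ethers over palladium on carbon is neutral and reducing, so the aryl ketone, the methyl ethers, both stereocentres and the oxidation-prone hydroquinone ring should be left intact.

Compound list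
1 | 5-fluoro-1,2,3-trimethoxybenzene | COc1cc(F)cc(OC)c1OC | starting material
2 | (6-fluoro-2,3,4-trimethoxyphenyl)lithium | COc1cc(F)c([Li])c(OC)c1OC | intermediate
3 | 1-(6-fluoro-2,3,4-trimethoxyphenyl)ethan-1-one | COc1cc(F)c(C(C)=O)c(OC)c1OC | intermediate
4 | 4,4,4-trifluoro-1-(6-fluoro-2,3,4-trimethoxyphenyl)butane-1,3-dione | COc1cc(F)c(C(=O)CC(=O)C(F)(F)F)c(OC)c1OC | intermediate
5 | 2-diazo-1-(6-fluoro-2,3,4-trimethoxyphenyl)ethan-1-one | COc1cc(F)c(C(=O)C=[N+]=[N-])c(OC)c1OC | intermediate
6 | 2-methoxyhydroquinone (2-methoxybenzene-1,4-diol) | COc1cc(O)ccc1O | starting material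
7 | 1,4-bis(benzyloxy)-2-methoxybenzene | COc1cc(OCc2ccccc2)ccc1OCc1ccccc1 | intermediate
8 | N-{[2,5-bis(benzyloxy)-4-methoxyphenyl]methylidene}-N-methylmethanaminium dichlorophosphate | COc1cc(OCc2ccccc2)c(C=[N+](C)C)cc1OCc1ccccc1.[O-]P(=O)(Cl)Cl | intermediate
9 | 2,5-bis(benzyloxy)-4-methoxybenzaldehyde | COc1cc(OCc2ccccc2)c(C=O)cc1OCc1ccccc1 | intermediate
10 | methanol | CO | starting material
11 | (2R,3R)-3-[2,5-bis(benzyloxy)-4-methoxyphenyl]-1-(6-fluoro-2,3,4-trimethoxyphenyl)-3-hydroxy-2-methoxypropan-1-one | COc1cc(OCc2ccccc2)c([C@@H](O)[C@@H](OC)C(=O)c2c(F)cc(OC)c(OC)c2OC)cc1OCc1ccccc1 | intermediate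
12 | (2R,3R)-2-[2,5-bis(benzyloxy)-4-methoxyphenyl]-3,5,6,7-tetramethoxy-2,3-dihydro-4H-chromen-4-one | COc1cc(OCc2ccccc2)c([C@H]2Oc3cc(OC)c(OC)c(OC)c3C(=O)[C@@H]2OC)cc1OCc1ccccc1 | intermediate
13 | (2R,3R)-2-(2,5-dihydroxy-4-methoxyphenyl)-3,5,6,7-tetramethoxy-2,3-dihydro-4H-chromen-4-one | COc1cc(O)c([C@H]2Oc3cc(OC)c(OC)c(OC)c3C(=O)[C@@H]2OC)cc1O | target

Total step count: 7. Longest linear sequence: 5 steps (steps 1, 2, 5, 6, 7, or equally steps 3, 4, 5, 6, 7).

Steps most likely to fail

Step 5. Three processes threaten it. The 1,2-proton shift in the oxonium ylide may outpace addition to an aldehyde deactivated by ortho and para oxygen donors, so that plain O–H insertion becomes the main course. The carbenoid may be captured by the neighbouring ring A methoxy oxygen, giving a five-membered cyclic oxonium ylide. Facial or anti/syn discrimination may be poor; an anti/syn mixture of uniform carbinol configuration would still be usable, because C3 equilibrates to trans in step 6. The fallback is carbene-free and stepwise, with resolution; it sets out from 1 and 9 and comes back at 12. Compound 1 is lithiated as in step 1 and the aryllithium is acylated with N,2-dimethoxy-N-methylacetamide (THF, −78 °C) to give 1-(6-fluoro-2,3,4-trimethoxyphenyl)-2-methoxyethan-1-one F1. This ketone is also the by-product expected from the proton-shift pathway, so material from failed runs can be pooled. Its lithium enolate (LiN(i-Pr)2, THF, −78 °C) is added to 9 to give racemic 3-[2,5-bis(benzyloxy)-4-methoxyphenyl]-1-(6-fluoro-2,3,4-trimethoxyphenyl)-3-hydroxy-2-methoxypropan-1-one F2 as an anti/syn mixture. Cs2CO3 in DMF, as in step 6 but continued until C3 has equilibrated, should give racemic trans-2-[2,5-bis(benzyloxy)-4-methoxyphenyl]-3,5,6,7-tetramethoxy-2,3-dihydro-4H-chromen-4-one F3. Preparative chromatography on a chiral stationary phase then delivers the (2R,3R) enantiomer, which is 12.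

Step 6. The alkoxide may undergo retro-aldol cleavage, and recombination would scramble both centres. Base may also dehydrate 11 to the α-methoxychalcone. After closure, enolisation at C3 followed by β-elimination of the ring oxygen and re-addition would erode C2. All three gain ground if substitution on the donor-rich ring A is slow. The fallback masks the nucleophile and removes the stoichiometric base; it sets out from 11 and comes back at 12. Compound 11 is silylated (Me3SiCl, imidazole, CH2Cl2, 0 °C) to (2R,3R)-3-[2,5-bis(benzyloxy)-4-methoxyphenyl]-1-(6-fluoro-2,3,4-trimethoxyphenyl)-2-methoxy-3-[(trimethylsilyl)oxy]propan-1-one F4. This is treated with a catalytic amount of anhydrous CsF (18-crown-6, DMF, rt). Fluoride unmasks the alkoxide only in catalytic concentration, the substitution releases fluoride again, and silicon removes it as Me3SiF. Ring closure should thus run as a fluoride-relayed desilylative SNAr, a known reaction of silyl ethers with activated aryl fluorides.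

Step 7. Hydrogenolytic opening of the benzylic C2–O1 bond (activated by the electron-rich ring B) or reduction at C4 may compete with debenzylation, and the freed hydroquinone may oxidise in air during work-up. The fallback is a non-reductive Lewis acid debenzylation; it sets out from 12 and comes back at 13. Compound 12 is treated with BCl3 and pentamethylbenzene as benzyl cation scavenger (CH2Cl2, −78 °C) and quenched with MeOH at −78 °C. The low temperature is meant to outrun chelation-assisted cleavage of the C5 methoxy group next to the ketone. No new compound is formed (F0).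

Further compounds
F1 | step 5 | 1-(6-fluoro-2,3,4-trimethoxyphenyl)-2-methoxyethan-1-one | COCC(=O)c1c(F)cc(OC)c(OC)c1OC
F2 | step 5 | racemic 3-[2,5-bis(benzyloxy)-4-methoxyphenyl]-1-(6-fluoro-2,3,4-trimethoxyphenyl)-3-hydroxy-2-methoxypropan-1-one (anti/syn mixture) | COc1cc(OCc2ccccc2)c(C(O)C(OC)C(=O)c2c(F)cc(OC)c(OC)c2OC)cc1OCc1ccccc1
F3 | step 5 | racemic trans-2-[2,5-bis(benzyloxy)-4-methoxyphenyl]-3,5,6,7-tetramethoxy-2,3-dihydro-4H-chromen-4-one (12 plus its (2S,3S) enantiomer) | COc1cc(OCc2ccccc2)c([C@H]2Oc3cc(OC)c(OC)c(OC)c3C(=O)[C@@H]2OC)cc1OCc1ccccc1.COc1cc(OCc2ccccc2)c([C@@H]2Oc3cc(OC)c(OC)c(OC)c3C(=O)[C@H]2OC)cc1OCc1ccccc1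
F4 | step 6 | (2R,3R)-3-[2,5-bis(benzyloxy)-4-methoxyphenyl]-1-(6-fluoro-2,3,4-trimethoxyphenyl)-2-methoxy-3-[(trimethylsilyl)oxy]propan-1-one | COc1cc(OCc2ccccc2)c([C@@H](O[Si](C)(C)C)[C@@H](OC)C(=O)c2c(F)cc(OC)c(OC)c2OC)cc1OCc1ccccc1
F0 | step 7 | none | none
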